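**Plan**
- Atom labels: ring A (4-hydroxy-3,5-dimethoxyphenyl) sits on C7; the chain is C7(OH)–C8(O–ring B)–C9(OH); ring B carries the chain C7'–C8'(OH)–C9'(OH).
- Cuts: C1(ring A)–C7 and C7–C8 (both in the key step), C8–O(ring B), C8–C9, and C1'(ring B)–C7'.
- Enabling feature: C9, C8 and C7 form a chain in which C8 bears the ring B ether oxygen and C7 bears ring A plus OH, so C8 and C7 can each be inserted as CHCl into a C–B bond and then substituted.
- Forward order: ring B phenol from an aryl Grignard reagent and (S)-benzyl glycidyl ether; C9 boronate, C8 insertion, aryloxide substitution, C7 insertion with ring A aryl transfer, C–B oxidation, hydrogenolysis. No ring is formed.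
- Stereochemistry: C8' comes from the glycidyl ether; C8 and C7 both come from one (R,R)-1,2-dicyclohexylethane-1,2-diol (DICHED) director through (S)-chlorides and inversions; C7–B to C7–OH with retention gives threo (7S,8S).

Key step: step 10

Assumption: boronic esters of (R,R)-1,2-diols are taken to give the (S)-α-chloro boronic ester (priority Cl > C > B) on insertion of (dichloromethyl)lithium, at C8 and at C7 alike.

**Route**

Step 1
Reactants: 1 4-bromo-2,6-dimethoxyphenol
Product: 2 5-bromo-1,3-dimethoxy-2-(methoxymethoxy)benzene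
Conditions: MOMCl, K2CO3, DMF, 0 °C to rt
Reagents that add atoms: chloromethyl methyl ether COCCl
Why: Williamson-type O-alkylation of the phenoxide by the reactive chloromethyl ether should proceed despite the two flanking methoxy groups, and the acetal tolerates Mg insertion and NaH.

Step 2
Reactants: 2 5-bromo-1,3-dimethoxy-2-(methoxymethoxy)benzene; 3 (S)-benzyl glycidyl ether
Product: 5 (2S)-1-(benzyloxy)-3-[3,5-dimethoxy-4-(methoxymethoxy)phenyl]propan-2-ol, via arylmagnesium bromide 4 (not isolated)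
Conditions: Mg, I2 (cat.), THF, 50 °C; then CuI (cat.), 3, THF, −30 to 0 °C
Reagents that add atoms: none
Why: Grignard formation followed by CuI-catalysed SN2 opening of the terminal epoxide at its CH2 carbon forms C1'–C7'; the stereocentre of 3 is not touched and becomes (S)-C8'.

Step 3
Reactants: 5 (2S)-1-(benzyloxy)-3-[3,5-dimethoxy-4-(methoxymethoxy)phenyl]propan-2-ol
Product: 7 5-[(2S)-2,3-bis(benzyloxy)propyl]-1,3-dimethoxy-2-(methoxymethoxy)benzene, via sodium alkoxide 6 (not isolated)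
Conditions: NaH, THF, 0 °C; BnBr, n-Bu4NI (cat.), 0 °C to rt
Reagents that add atoms: benzyl bromide BrCc1ccccc1
Why: Williamson etherification of the secondary alkoxide; the aryl MOM ether is inert to NaH and C8' is not involved.

Step 4
Reactants: 7 5-[(2S)-2,3-bis(benzyloxy)propyl]-1,3-dimethoxy-2-(methoxymethoxy)benzene
Product: 8 4-[(2S)-2,3-bis(benzyloxy)propyl]-2,6-dimethoxyphenol
Conditions: conc. HCl (cat.), MeOH, 45 °C
Reagents that add atoms: none
Why: acid-catalysed acetal exchange with methanol removes the aryl MOM group, while alkyl benzyl ethers and aryl methyl ethers are stable.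

Step 5
Reactants: 9 potassium (benzyloxymethyl)trifluoroborate; 10 (1R,2R)-1,2-dicyclohexylethane-1,2-diol
Product: 11 (4R,5R)-2-(benzyloxymethyl)-4,5-dicyclohexyl-1,3,2-dioxaborolane
Conditions: TMSCl (3 equiv), MeCN, rt
Reagents that add atoms: none
Why: TMSCl strips fluoride from the trifluoroborate and the electrophilic borane is captured by the diol as the five-membered boronic ester (trifluoroborate to boronic ester interconversion); no stereocentre is formed.

Step 6
Reactants: 11 (4R,5R)-2-(benzyloxymethyl)-4,5-dicyclohexyl-1,3,2-dioxaborolane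
Product: 13 (4R,5R)-2-[(1S)-2-(benzyloxy)-1-chloroethyl]-4,5-dicyclohexyl-1,3,2-dioxaborolane, via lithium dichloromethylborate 12 (not isolated)
Conditions: CH2Cl2, n-BuLi, THF, −100 °C; 11; ZnCl2 (THF), −100 °C to rt
Reagents that add atoms: dichloromethane ClCCl
Why: Matteson asymmetric homologation: (dichloromethyl)lithium adds to boron and ZnCl2 promotes the 1,2-shift of the C9 carbon with loss of the chloride selected by the C2-symmetric (R,R)-diol, which should give the (S)-chloride at C8.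

Step 7
Reactants: 8 4-[(2S)-2,3-bis(benzyloxy)propyl]-2,6-dimethoxyphenol; 13 (4R,5R)-2-[(1S)-2-(benzyloxy)-1-chloroethyl]-4,5-dicyclohexyl-1,3,2-dioxaborolane
Product: 16 (4R,5R)-2-[(1R)-2-(benzyloxy)-1-{4-[(2S)-2,3-bis(benzyloxy)propyl]-2,6-dimethoxyphenoxy}ethyl]-4,5-dicyclohexyl-1,3,2-dioxaborolane, via sodium aryloxide 14 (not isolated), via aryloxyborate 15 (not isolated)
Conditions: 8, NaH, THF, 0 °C; then 13, THF/DMSO, rt, under Ar
Reagents that add atoms: none
Why: substitution of an α-chloro boronic ester by an oxygen nucleophile (Matteson substitution): the aryloxide adds to boron and shifts to C8 anti to the departing chloride, so inversion should convert (S)-13 into (R)-16.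

Step 8
Reactants: 1 4-bromo-2,6-dimethoxyphenol
Product: 17 2-(benzyloxy)-5-bromo-1,3-dimethoxybenzene
Conditions: BnBr, K2CO3, DMF, rt
Reagents that add atoms: benzyl bromide BrCc1ccccc1
Why: Williamson benzylation of the phenol, giving a ring A protecting group that survives Grignard chemistry and alkaline peroxide and is removed in the final hydrogenolysis.

Step 9
Reactants: 17 2-(benzyloxy)-5-bromo-1,3-dimethoxybenzene
Product: 18 [4-(benzyloxy)-3,5-dimethoxyphenyl]magnesium bromide (titrated THF solution)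
Conditions: Mg, I2 (cat.), THF, 50 °C
Reagents that add atoms: magnesium [Mg]
Why: oxidative insertion of Mg into the aryl–Br bond (Grignard formation); the benzyl and methyl ethers are inert.

Step 10
Reactants: 16 (4R,5R)-2-[(1R)-2-(benzyloxy)-1-{4-[(2S)-2,3-bis(benzyloxy)propyl]-2,6-dimethoxyphenoxy}ethyl]-4,5-dicyclohexyl-1,3,2-dioxaborolane; 18 [4-(benzyloxy)-3,5-dimethoxyphenyl]magnesium bromide
Product: 22 (4R,5R)-2-[(1S,2R)-3-(benzyloxy)-1-[4-(benzyloxy)-3,5-dimethoxyphenyl]-2-{4-[(2S)-2,3-bis(benzyloxy)propyl]-2,6-dimethoxyphenoxy}propyl]-4,5-dicyclohexyl-1,3,2-dioxaborolane, via lithium dichloromethylborate 19 (not isolated), via alpha-chloro boronate 20 (not isolated), via magnesium arylborate 21 (not isolated)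
Conditions: CH2Cl2, n-BuLi, THF, −100 °C; 16; ZnCl2 (2 equiv), −100 °C to rt; then 18 (excess), −78 °C to rt
Reagents that add atoms: dichloromethane ClCCl
Why: (Dichloromethyl)lithium adds to the boron of 16 to give borate 19, and ZnCl2 triggers the 1,2-shift of C8 (with retention) onto the CHCl2 carbon with loss of one of the two diastereotopic chlorides, which forms C7–C8 and chloride 20; Grignard reagent 18 then gives arylborate 21, whose aryl group moves from boron to C7 with inversion and loss of chloride, which forms C1–C7. The closest known reaction type is the Matteson asymmetric homologation of α-alkoxy boronic esters of C2-symmetric diols followed by Grignard substitution. No ring is closed. The C7 stereocentre is controlled by the (R,R)-DICHED ring, which selects the chloride that leaves so that 20 should be the (1S)-chloride, and the stereospecific inversion then gives (1S)-22; because carbon enters at C7 and boron later becomes oxygen, the same director that set C8 delivers the threo pair. The step needs both 1,2-shifts to outrun β-elimination of the ring B aryloxide and chloride-induced epimerisation of 20: excess ZnCl2 binds free chloride and accelerates the shifts, the Grignard reagent is added at −78 °C, and the electron-rich 2,6-dimethoxyaryloxide is a comparatively poor leaving group.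

Step 11
Reactants: 22 (4R,5R)-2-[(1S,2R)-3-(benzyloxy)-1-[4-(benzyloxy)-3,5-dimethoxyphenyl]-2-{4-[(2S)-2,3-bis(benzyloxy)propyl]-2,6-dimethoxyphenoxy}propyl]-4,5-dicyclohexyl-1,3,2-dioxaborolane
Product: 24 (1S,2S)-3-(benzyloxy)-1-[4-(benzyloxy)-3,5-dimethoxyphenyl]-2-{4-[(2S)-2,3-bis(benzyloxy)propyl]-2,6-dimethoxyphenoxy}propan-1-ol, via borate ester 23 (not isolated)
Conditions: 30% H2O2, 2 M NaOH, THF, 0 °C to rt
Reagents that add atoms: hydrogen peroxide OO
Why: alkaline peroxide oxidation of the C–B bond: hydroperoxide adds to boron and C7 shifts from B to O with retention, and hydrolysis of borate ester 23 should give the threo (1S,2S) alcohol and release the diol for recovery.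

Step 12
Reactants: 24 (1S,2S)-3-(benzyloxy)-1-[4-(benzyloxy)-3,5-dimethoxyphenyl]-2-{4-[(2S)-2,3-bis(benzyloxy)propyl]-2,6-dimethoxyphenoxy}propan-1-ol
Product: 25 (1S,2S)-1-(4-hydroxy-3,5-dimethoxyphenyl)-2-{4-[(2S)-2,3-dihydroxypropyl]-2,6-dimethoxyphenoxy}propane-1,3-diol (CNP0229130.2)
Conditions: H2 (1 atm), 10% Pd/C, EtOAc/MeOH, rt
Reagents that add atoms: none
Why: hydrogenolysis of the four O-benzyl groups over Pd/C; under neutral conditions the benzylic C7–OH and the C8–O aryl ether are cleaved far more slowly, and no stereocentre is affected.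

**Compound list**

1 | 4-bromo-2,6-dimethoxyphenol | COc1cc(Br)cc(OC)c1O | starting material
2 | 5-bromo-1,3-dimethoxy-2-(methoxymethoxy)benzene | COCOc1c(OC)cc(Br)cc1OC | intermediate
3 | (S)-benzyl glycidyl ether | C1[C@H](O1)COCc2ccccc2 | starting material
4 | [3,5-dimethoxy-4-(methoxymethoxy)phenyl]magnesium bromide | COCOc1c(OC)cc([Mg]Br)cc1OC | intermediate
5 | (2S)-1-(benzyloxy)-3-[3,5-dimethoxy-4-(methoxymethoxy)phenyl]propan-2-ol | COCOc1c(OC)cc(C[C@H](O)COCc2ccccc2)cc1OC | intermediate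
6 | sodium (2S)-1-(benzyloxy)-3-[3,5-dimethoxy-4-(methoxymethoxy)phenyl]propan-2-olate | [Na+].COCOc1c(OC)cc(C[C@H]([O-])COCc2ccccc2)cc1OC | intermediate
7 | 5-[(2S)-2,3-bis(benzyloxy)propyl]-1,3-dimethoxy-2-(methoxymethoxy)benzene | COCOc1c(OC)cc(C[C@H](OCc2ccccc2)COCc2ccccc2)cc1OC | intermediate
8 | 4-[(2S)-2,3-bis(benzyloxy)propyl]-2,6-dimethoxyphenol | COc1cc(C[C@H](OCc2ccccc2)COCc2ccccc2)cc(OC)c1O | intermediate
9 | potassium (benzyloxymethyl)trifluoroborate | [K+].F[B-](F)(F)COCc1ccccc1 | starting material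
10 | (1R,2R)-1,2-dicyclohexylethane-1,2-diol, (R,R)-DICHED | O[C@H](C1CCCCC1)[C@H](O)C1CCCCC1 | starting material
11 | (4R,5R)-2-(benzyloxymethyl)-4,5-dicyclohexyl-1,3,2-dioxaborolane | c1ccccc1COCB1O[C@H](C2CCCCC2)[C@@H](C2CCCCC2)O1 | intermediate
12 | lithium (4R,5R)-2-(benzyloxymethyl)-2-(dichloromethyl)-4,5-dicyclohexyl-1,3,2-dioxaborolan-2-uide | [Li+].ClC(Cl)[B-]1(COCc2ccccc2)O[C@H](C2CCCCC2)[C@@H](C2CCCCC2)O1 | intermediate
13 | (4R,5R)-2-[(1S)-2-(benzyloxy)-1-chloroethyl]-4,5-dicyclohexyl-1,3,2-dioxaborolane | Cl[C@H](COCc1ccccc1)B1O[C@H](C2CCCCC2)[C@@H](C2CCCCC2)O1 | intermediate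
14 | sodium 4-[(2S)-2,3-bis(benzyloxy)propyl]-2,6-dimethoxyphenolate | [Na+].COc1cc(C[C@H](OCc2ccccc2)COCc2ccccc2)cc(OC)c1[O-] | intermediate
15 | sodium (4R,5R)-2-[(1S)-2-(benzyloxy)-1-chloroethyl]-2-{4-[(2S)-2,3-bis(benzyloxy)propyl]-2,6-dimethoxyphenoxy}-4,5-dicyclohexyl-1,3,2-dioxaborolan-2-uide | [Na+].COc1cc(C[C@H](OCc2ccccc2)COCc2ccccc2)cc(OC)c1O[B-]1([C@H](Cl)COCc2ccccc2)O[C@H](C2CCCCC2)[C@@H](C2CCCCC2)O1 | intermediate
16 | (4R,5R)-2-[(1R)-2-(benzyloxy)-1-{4-[(2S)-2,3-bis(benzyloxy)propyl]-2,6-dimethoxyphenoxy}ethyl]-4,5-dicyclohexyl-1,3,2-dioxaborolane | COc1cc(C[C@H](OCc2ccccc2)COCc2ccccc2)cc(OC)c1O[C@@H](COCc1ccccc1)B1O[C@H](C2CCCCC2)[C@@H](C2CCCCC2)O1 | intermediate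
17 | 2-(benzyloxy)-5-bromo-1,3-dimethoxybenzene | COc1cc(Br)cc(OC)c1OCc1ccccc1 | intermediate
18 | [4-(benzyloxy)-3,5-dimethoxyphenyl]magnesium bromide | COc1cc([Mg]Br)cc(OC)c1OCc1ccccc1 | intermediate
19 | lithium (4R,5R)-2-[(1R)-2-(benzyloxy)-1-{4-[(2S)-2,3-bis(benzyloxy)propyl]-2,6-dimethoxyphenoxy}ethyl]-2-(dichloromethyl)-4,5-dicyclohexyl-1,3,2-dioxaborolan-2-uide | [Li+].COc1cc(C[C@H](OCc2ccccc2)COCc2ccccc2)cc(OC)c1O[C@@H](COCc1ccccc1)[B-]1(C(Cl)Cl)O[C@H](C2CCCCC2)[C@@H](C2CCCCC2)O1 | intermediate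
20 | (4R,5R)-2-[(1S,2S)-3-(benzyloxy)-2-{4-[(2S)-2,3-bis(benzyloxy)propyl]-2,6-dimethoxyphenoxy}-1-chloropropyl]-4,5-dicyclohexyl-1,3,2-dioxaborolane | COc1cc(C[C@H](OCc2ccccc2)COCc2ccccc2)cc(OC)c1O[C@@H](COCc1ccccc1)[C@@H](Cl)B1O[C@H](C2CCCCC2)[C@@H](C2CCCCC2)O1 | intermediate
21 | bromomagnesium (4R,5R)-2-[4-(benzyloxy)-3,5-dimethoxyphenyl]-2-[(1S,2S)-3-(benzyloxy)-2-{4-[(2S)-2,3-bis(benzyloxy)propyl]-2,6-dimethoxyphenoxy}-1-chloropropyl]-4,5-dicyclohexyl-1,3,2-dioxaborolan-2-uide | Br[Mg+].COc1cc(C[C@H](OCc2ccccc2)COCc2ccccc2)cc(OC)c1O[C@@H](COCc1ccccc1)[C@@H](Cl)[B-]1(c2cc(OC)c(OCc3ccccc3)c(OC)c2)O[C@H](C2CCCCC2)[C@@H](C2CCCCC2)O1 | intermediate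
22 | (4R,5R)-2-[(1S,2R)-3-(benzyloxy)-1-[4-(benzyloxy)-3,5-dimethoxyphenyl]-2-{4-[(2S)-2,3-bis(benzyloxy)propyl]-2,6-dimethoxyphenoxy}propyl]-4,5-dicyclohexyl-1,3,2-dioxaborolane | COc1cc(C[C@H](OCc2ccccc2)COCc2ccccc2)cc(OC)c1O[C@@H](COCc1ccccc1)[C@H](c1cc(OC)c(OCc2ccccc2)c(OC)c1)B1O[C@H](C2CCCCC2)[C@@H](C2CCCCC2)O1 | intermediate
23 | (4R,5R)-2-[(1S,2S)-3-(benzyloxy)-1-[4-(benzyloxy)-3,5-dimethoxyphenyl]-2-{4-[(2S)-2,3-bis(benzyloxy)propyl]-2,6-dimethoxyphenoxy}propoxy]-4,5-dicyclohexyl-1,3,2-dioxaborolane | COc1cc(C[C@H](OCc2ccccc2)COCc2ccccc2)cc(OC)c1O[C@@H](COCc1ccccc1)[C@H](c1cc(OC)c(OCc2ccccc2)c(OC)c1)OB1O[C@H](C2CCCCC2)[C@@H](C2CCCCC2)O1 | intermediate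
24 | (1S,2S)-3-(benzyloxy)-1-[4-(benzyloxy)-3,5-dimethoxyphenyl]-2-{4-[(2S)-2,3-bis(benzyloxy)propyl]-2,6-dimethoxyphenoxy}propan-1-ol | COc1cc(C[C@H](OCc2ccccc2)COCc2ccccc2)cc(OC)c1O[C@@H](COCc1ccccc1)[C@@H](O)c1cc(OC)c(OCc2ccccc2)c(OC)c1 | intermediate
25 | (1S,2S)-1-(4-hydroxy-3,5-dimethoxyphenyl)-2-{4-[(2S)-2,3-dihydroxypropyl]-2,6-dimethoxyphenoxy}propane-1,3-diol | COc1cc([C@H](O)[C@H](CO)Oc2c(OC)cc(C[C@H](O)CO)cc2OC)cc(OC)c1O | target

**Count and risks**

Total step count: 12. Longest linear sequence: 8 steps (steps 1, 2, 3, 4, 7, 10, 11, 12 from 4-bromo-2,6-dimethoxyphenol).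

Steps most likely to fail:

1. Step 10. The ring B aryloxide may be lost by β-elimination from borate 21 (or from 19), or the chloride-selecting shift may give incomplete control at C7. The fallback sets out from 20, obtained by stopping step 10 before the Grignard addition and working up by extraction. Oxidation of the α-chloro boronate with H2O2 in NaHCO3-buffered THF/H2O should give (2S)-3-(benzyloxy)-2-{4-[(2S)-2,3-bis(benzyloxy)propyl]-2,6-dimethoxyphenoxy}propanal F2 and free the diol. Addition of 18 to F2 precomplexed with MgBr2·OEt2 in CH2Cl2 at −78 °C should follow the Cram-chelate model through the C8 ether oxygen and favour the threo alcohol. Any erythro isomer would be removed by chromatography, and the fallback comes back to the route at 24.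

2. Step 7. Slow substitution by the hindered 2,6-disubstituted aryloxide may allow chloride-exchange epimerisation at C8 or β-elimination of benzyloxide from the borate. The fallback sets out from 11. (Dibromomethyl)lithium, generated in situ (CH2Br2, LDA, THF, −78 °C, then ZnCl2, to rt), should insert to give the more reactive (4R,5R)-2-[(1S)-2-(benzyloxy)-1-bromoethyl]-4,5-dicyclohexyl-1,3,2-dioxaborolane F1. Treatment of F1 with sodium aryloxide 14 in THF at 0 °C should displace bromide with inversion, and the fallback comes back to the route at 16.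

3. Step 11. Hydroxide may induce β-elimination of the aryloxide from the hydroxyborate of 22, or hydroperoxide may attack the hindered dicyclohexyl dioxaborolane only slowly. The fallback sets out from 22. KHF2 in MeOH/H2O should convert it into potassium [(1S,2R)-3-(benzyloxy)-1-[4-(benzyloxy)-3,5-dimethoxyphenyl]-2-{4-[(2S)-2,3-bis(benzyloxy)propyl]-2,6-dimethoxyphenoxy}propyl]trifluoroborate F3 with recovery of the diol. Oxidation of F3 with Oxone in acetone/H2O at rt, near neutral and with retention at C7, comes back to the route at 24.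

**Further compounds**

F1 | step 7 | (4R,5R)-2-[(1S)-2-(benzyloxy)-1-bromoethyl]-4,5-dicyclohexyl-1,3,2-dioxaborolane | Br[C@H](COCc1ccccc1)B1O[C@H](C2CCCCC2)[C@@H](C2CCCCC2)O1
F2 | step 10 | (2S)-3-(benzyloxy)-2-{4-[(2S)-2,3-bis(benzyloxy)propyl]-2,6-dimethoxyphenoxy}propanal | COc1cc(C[C@H](OCc2ccccc2)COCc2ccccc2)cc(OC)c1O[C@@H](COCc1ccccc1)C=O
F3 | step 11 | potassium [(1S,2R)-3-(benzyloxy)-1-[4-(benzyloxy)-3,5-dimethoxyphenyl]-2-{4-[(2S)-2,3-bis(benzyloxy)propyl]-2,6-dimethoxyphenoxy}propyl]trifluoroborate | [K+].COc1cc(C[C@H](OCc2ccccc2)COCc2ccccc2)cc(OC)c1O[C@@H](COCc1ccccc1)[C@H](c1cc(OC)c(OCc2ccccc2)c(OC)c1)[B-](F)(F)F
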